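**Plan**

- The target is robinetinidol (rings A, B, C) joined C4→C8 to (+)-catechin (rings D, E, F). Retrosynthetic cuts, in order: the nine O–benzyl bonds; C3–O and C4–H (back to a C3=C4 alkene); O1–C2 of ring C; C4–C8 (ring D); the Cα=Cβ bond of a chalcone.
- Forward: rings D/E/F are bought as (+)-catechin and lithiated at C8; rings A and B are joined as a 2′-hydroxychalcone; the aryllithium adds to the chalcone carbonyl (the future C4), which fixes the 4→8 linkage; ring C is closed last through O1–C2; the C3=C4 alkene is then hydroborated and all benzyl groups are removed.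
- Enabling feature: C4 carries ring A (with O1 ortho, on C8a) and ring D and is allylic to C2, which is benzylic to ring B. A C4 carbinol therefore ionises under weak acid to a 1,1,3-triarylallyl cation (a protonated vinylogous ortho-quinone methide, O1–C8a–C4a–C4–C3–C2) that O1 captures at C2.
- Stereochemistry: C2 and C3 of the catechin unit are bought; C2 of ring C is set during ring closure by a chiral Brønsted acid; C3 and C4 are relayed from C2 together in one syn hydroboration anti to ring B (2,3-trans-3,4-trans, 4α).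

Key step: step 8

Assumption: rotation about the C4–C8 bond gives rotamers, not separable atropisomers, at every stage; which antipode of the acid catalyst gives the (2S)-flavene must be found by trying both; 5 and 6 are bought.

**Route**

Step 1
Reactants: 1 (+)-catechin
Product: 2 5,7,3′,4′-tetra-O-benzyl-(+)-catechin
Conditions: BnBr, K2CO3, DMF, −20 °C to rt
Reagents that add atoms: benzyl bromide, BrCc1ccccc1
Why: Williamson etherification of the four phenols with a weak base that leaves the secondary 3-OH and both stereocenters untouched.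

Step 2
Reactants: 2 5,7,3′,4′-tetra-O-benzyl-(+)-catechin
Product: 3 3,5,7,3′,4′-penta-O-benzyl-(+)-catechin
Conditions: NaH, BnBr, DMF, 0 °C to rt
Reagents that add atoms: benzyl bromide, BrCc1ccccc1
Why: Williamson etherification of the remaining alkoxide; with no free phenol left, base-induced opening of ring F (the epimerisation pathway at C2) is not available.

Step 3
Reactants: 3 3,5,7,3′,4′-penta-O-benzyl-(+)-catechin
Product: 4 8-bromo-3,5,7,3′,4′-penta-O-benzyl-(+)-catechin
Conditions: NBS, CH2Cl2, −78 °C to rt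
Reagents that add atoms: N-bromosuccinimide, O=C1CCC(=O)N1Br
Why: electrophilic aromatic bromination of the most electron-rich ring D, which on fully O-protected catechins should go to C8 in preference to C6.

Step 4
Reactants: 5 1-[4-(benzyloxy)-2-hydroxyphenyl]ethan-1-one; 6 3,4,5-tris(benzyloxy)benzaldehyde
Product: 7 (E)-1-[4-(benzyloxy)-2-hydroxyphenyl]-3-[3,4,5-tris(benzyloxy)phenyl]prop-2-en-1-one
Conditions: KOH, EtOH/THF, rt; then aq. HCl to pH 5
Reagents that add atoms: none
Why: Claisen–Schmidt aldol condensation gives the thermodynamic (E)-enone, and a 2′-hydroxychalcone without a 6′-oxygen stays open-chain as its phenoxide in strong base.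

Step 5
Reactants: 7 2′-hydroxychalcone
Product: 8 (E)-1-[4-(benzyloxy)-2-(tert-butyldimethylsilyloxy)phenyl]-3-[3,4,5-tris(benzyloxy)phenyl]prop-2-en-1-one
Conditions: TBSCl, imidazole, DMAP (cat.), DMF, rt
Reagents that add atoms: tert-butyldimethylsilyl chloride, CC(C)(C)[Si](C)(C)Cl
Why: silylation masks the acidic phenol, which would otherwise quench the aryllithium and deactivate the carbonyl as a chelated phenoxide, and the silyl ether can later be removed without acid.

Step 6
Reactants: 4 8-bromo-3,5,7,3′,4′-penta-O-benzyl-(+)-catechin; 8 silylated chalcone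
Product: 10 (E)-1-[4-(benzyloxy)-2-(tert-butyldimethylsilyloxy)phenyl]-1-(penta-O-benzylcatechin-8-yl)-3-[3,4,5-tris(benzyloxy)phenyl]prop-2-en-1-ol (both carbinol epimers), via aryllithium 9 (not isolated)
Conditions: 4, n-BuLi, THF, −78 °C; then 8 in THF, −78 °C; H2O quench at −78 °C
Reagents that add atoms: none
Why: bromine–lithium exchange followed by 1,2-addition of the hard aryllithium to the enone carbonyl forms the C4–C8 bond with the regiochemistry fixed by the bromide; the carbinol configuration is irrelevant because this centre is ionised in step 8, and the cold quench is meant to forestall O-to-O silyl migration.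

Step 7
Reactants: 10 silylated tertiary allylic alcohol
Product: 11 (E)-1-[4-(benzyloxy)-2-hydroxyphenyl]-1-(penta-O-benzylcatechin-8-yl)-3-[3,4,5-tris(benzyloxy)phenyl]prop-2-en-1-ol (both carbinol epimers)
Conditions: TBAF, THF, 0 °C; cold water work-up; crude used at once (no silica)
Reagents that add atoms: none
Why: fluoride cleaves the aryl silyl ether under basic conditions in which the acid-labile tertiary carbinol cannot ionise, so the free phenol is released without a racemic background cyclisation.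

Step 8
Reactants: 11 phenol carbinol
Product: 13 (2S)-7-(benzyloxy)-2-[3,4,5-tris(benzyloxy)phenyl]-4-(penta-O-benzylcatechin-8-yl)-2H-chromene, via allyl cation 12 (not isolated)
Conditions: 3,3′-bis(2,4,6-triisopropylphenyl)-H8-BINOL N-triflyl phosphoramide (10 mol%, antipode by trial), 4 Å MS, toluene, −78 °C; Et3N quench
Reagents that add atoms: none
Why: The acid protonates the tertiary, doubly benzylic, allylic hydroxyl at C4, and loss of water gives the 1,1,3-triarylallyl cation 12 (the protonated vinylogous ortho-quinone methide of ring A) as a contact ion pair with the chiral phosphoramide anion, which is hydrogen-bonded to the ring-A phenol. The closest known reaction type is the Brønsted-acid-catalysed enantioselective dehydrative cyclisation (intramolecular SN1′ allylic substitution) of 2-(1-hydroxy-1,3-diarylallyl)phenols to 2,4-diaryl-2H-chromenes. Ring C closes by attack of O1 on the allyl terminus C2, a 6-endo-trig closure that becomes an oxa-6π electrocyclisation in the neutral limit. The new stereocenter C2 is controlled by the chiral counter-anion (catalyst control); because the catechin unit is enantiopure, the two C2 epimers are diastereomers, so a mismatch shows directly and the minor epimer can be removed. The step needs chemoselectivity for O1 over carbocyclisation to an indene and over the other oxygens, and face selectivity at C2: the ring-A hydroxyl is the only free nucleophile (every catechin oxygen, O7 included, is benzylated), ring closure needs only rotation about C3–C4 whereas indene formation would need E-to-Z isomerisation of C2=C3, and the low temperature is meant to suppress re-ionisation of the O1–C2 bond. The product has the same spatial arrangement at C2 as the target (descriptor S only because the C3=C4 alkene changes the priorities).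

Step 9
Reactants: 13 (2S)-flav-3-ene
Product: 15 7,3′,4′,5′-tetra-O-benzylrobinetinidol-(4α→8)-3,5,7,3′,4′-penta-O-benzylcatechin, via alkylborane 14 (not isolated)
Conditions: BH3·SMe2, THF, 0 °C to rt; then NaOH, H2O2, 0 °C to rt
Reagents that add atoms: hydrogen peroxide, OO
Why: Brown hydroboration–oxidation adds H and B syn across C3=C4 on the face anti to ring B at C2, with boron at the less substituted C3 (C4 is diaryl-substituted), and oxidation with retention gives 3-OH trans to ring B and H-4 cis to that OH, so C3 (S) and C4 (S, ring D α and equatorial) are both set from C2 in one event.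

Step 10
Reactants: 15 nona-O-benzyl dimer
Product: 16 robinetinidol-(4α→8)-catechin
Conditions: H2 (1 atm), Pd(OH)2/C, THF/MeOH, rt; filtration under argon, lyophilisation
Reagents that add atoms: none
Why: catalytic hydrogenolysis removes the eight aryl benzyl ethers and the one alkyl benzyl ether, while the cyclic benzylic C2–O1 bonds and the interflavan C–C bond should survive at atmospheric pressure and no stereocenter is touched.

**Compound list**

1 | (+)-catechin, (2R,3S)-2-(3,4-dihydroxyphenyl)chroman-3,5,7-triol | Oc1cc(O)c2c(c1)O[C@H](c1ccc(O)c(O)c1)[C@@H](O)C2 | starting material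
2 | 5,7,3′,4′-tetra-O-benzyl-(+)-catechin (2R,3S) | C(c3ccccc3)Oc1cc(OCc3ccccc3)c2c(c1)O[C@H](c4ccc(OCc3ccccc3)c(OCc3ccccc3)c4)[C@@H](O)C2 | intermediate
3 | 3,5,7,3′,4′-penta-O-benzyl-(+)-catechin (2R,3S) | C(c3ccccc3)Oc1cc(OCc3ccccc3)c2c(c1)O[C@H](c4ccc(OCc3ccccc3)c(OCc3ccccc3)c4)[C@@H](OCc3ccccc3)C2 | intermediate
4 | 8-bromo-3,5,7,3′,4′-penta-O-benzyl-(+)-catechin (2R,3S) | C(c3ccccc3)Oc1cc(OCc3ccccc3)c2c(c1Br)O[C@H](c4ccc(OCc3ccccc3)c(OCc3ccccc3)c4)[C@@H](OCc3ccccc3)C2 | intermediate
5 | 1-[4-(benzyloxy)-2-hydroxyphenyl]ethan-1-one | CC(=O)c1ccc(OCc2ccccc2)cc1O | starting material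
6 | 3,4,5-tris(benzyloxy)benzaldehyde | O=Cc1cc(OCc2ccccc2)c(OCc2ccccc2)c(OCc2ccccc2)c1 | starting material
7 | (E)-1-[4-(benzyloxy)-2-hydroxyphenyl]-3-[3,4,5-tris(benzyloxy)phenyl]prop-2-en-1-one | O=C(/C=C/c1cc(OCc2ccccc2)c(OCc2ccccc2)c(OCc2ccccc2)c1)c1ccc(OCc2ccccc2)cc1O | intermediate
8 | (E)-1-[4-(benzyloxy)-2-(tert-butyldimethylsilyloxy)phenyl]-3-[3,4,5-tris(benzyloxy)phenyl]prop-2-en-1-one | O=C(/C=C/c1cc(OCc2ccccc2)c(OCc2ccccc2)c(OCc2ccccc2)c1)c1ccc(OCc2ccccc2)cc1O[Si](C)(C)C(C)(C)C | intermediate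
9 | 8-lithio-3,5,7,3′,4′-penta-O-benzyl-(+)-catechin (2R,3S) | [Li]c1c(OCc3ccccc3)cc(OCc3ccccc3)c2c1O[C@H](c4ccc(OCc3ccccc3)c(OCc3ccccc3)c4)[C@@H](OCc3ccccc3)C2 | intermediate
10 | (E)-1-[4-(benzyloxy)-2-(tert-butyldimethylsilyloxy)phenyl]-1-(penta-O-benzylcatechin-8-yl)-3-[3,4,5-tris(benzyloxy)phenyl]prop-2-en-1-ol, both carbinol epimers | OC(/C=C/c1cc(OCc2ccccc2)c(OCc2ccccc2)c(OCc2ccccc2)c1)(c1ccc(OCc2ccccc2)cc1O[Si](C)(C)C(C)(C)C)c1c(OCc3ccccc3)cc(OCc3ccccc3)c2c1O[C@H](c4ccc(OCc3ccccc3)c(OCc3ccccc3)c4)[C@@H](OCc3ccccc3)C2 | intermediate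
11 | (E)-1-[4-(benzyloxy)-2-hydroxyphenyl]-1-(penta-O-benzylcatechin-8-yl)-3-[3,4,5-tris(benzyloxy)phenyl]prop-2-en-1-ol, both carbinol epimers | OC(/C=C/c1cc(OCc2ccccc2)c(OCc2ccccc2)c(OCc2ccccc2)c1)(c1ccc(OCc2ccccc2)cc1O)c1c(OCc3ccccc3)cc(OCc3ccccc3)c2c1O[C@H](c4ccc(OCc3ccccc3)c(OCc3ccccc3)c4)[C@@H](OCc3ccccc3)C2 | intermediate
12 | 1,1,3-triarylallyl cation (protonated vinylogous ortho-quinone methide of ring A), ion-paired with the catalyst anion | Oc1cc(OCc2ccccc2)ccc1[C+](/C=C/c1cc(OCc2ccccc2)c(OCc2ccccc2)c(OCc2ccccc2)c1)c1c(OCc3ccccc3)cc(OCc3ccccc3)c2c1O[C@H](c4ccc(OCc3ccccc3)c(OCc3ccccc3)c4)[C@@H](OCc3ccccc3)C2 | intermediate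
13 | (2S)-7-(benzyloxy)-2-[3,4,5-tris(benzyloxy)phenyl]-4-[(2R,3S)-penta-O-benzylcatechin-8-yl]-2H-chromene | C(c3ccccc3)Oc1ccc2c(c1)O[C@H](c1cc(OCc3ccccc3)c(OCc3ccccc3)c(OCc3ccccc3)c1)C=C2c1c(OCc3ccccc3)cc(OCc3ccccc3)c2c1O[C@H](c4ccc(OCc3ccccc3)c(OCc3ccccc3)c4)[C@@H](OCc3ccccc3)C2 | intermediate
14 | 3-boryl flavan (boron at C3 trans to ring B at C2 and trans to ring D at C4; 2,4-cis) | C(c3ccccc3)Oc1ccc2c(c1)O[C@H](c1cc(OCc3ccccc3)c(OCc3ccccc3)c(OCc3ccccc3)c1)[C@@H](B)[C@@H]2c1c(OCc3ccccc3)cc(OCc3ccccc3)c2c1O[C@H](c4ccc(OCc3ccccc3)c(OCc3ccccc3)c4)[C@@H](OCc3ccccc3)C2 | intermediate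
15 | 7,3′,4′,5′-tetra-O-benzylrobinetinidol-(4α→8)-3,5,7,3′,4′-penta-O-benzylcatechin (upper unit 2R,3S,4S; lower unit 2R,3S) | C(c3ccccc3)Oc1ccc2c(c1)O[C@H](c1cc(OCc3ccccc3)c(OCc3ccccc3)c(OCc3ccccc3)c1)[C@@H](O)[C@@H]2c1c(OCc3ccccc3)cc(OCc3ccccc3)c2c1O[C@H](c4ccc(OCc3ccccc3)c(OCc3ccccc3)c4)[C@@H](OCc3ccccc3)C2 | intermediate
16 | robinetinidol-(4α→8)-catechin (upper unit 2R,3S,4S; lower unit 2R,3S) | Oc1ccc2c(c1)O[C@H](c1cc(O)c(O)c(O)c1)[C@@H](O)[C@@H]2c1c(O)cc(O)c2c1O[C@H](c1ccc(O)c(O)c1)[C@@H](O)C2 | target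

**Step count and risks**

Total steps: 10. Longest linear sequence: 8 steps (steps 1–3 and 6–10, from (+)-catechin).

Steps most likely to fail:

1. Step 8. The catalyst may not discriminate the two faces of C2 well enough on this crowded, chiral substrate; a racemic background closure on traces of acid may compete; or the O1–C2 bond may re-ionise and scramble C2. Fallback, setting out from 11 and coming back at 13: cyclodehydration with an achiral acid (pyridinium p-toluenesulfonate, CH2Cl2, 0 °C) should give 13 together with its C2 epimer, the (2R)-flav-3-ene F1. Because the catechin unit is enantiopure, 13 and F1 are diastereomers and should be separable by chromatography. F1 is then returned to the mixture by brief treatment with the same acid (reversible ionisation of O1–C2 through cation 12) and separated again, so the material converges on 13. Stereocontrol thus moves from catalyst control to separation of diastereomers with recycling.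

2. Step 6. The hindered 2,6-dioxygenated aryllithium may add in the conjugate sense, may add incompletely to the crowded enone carbonyl, or the silyl group may migrate. Fallback, setting out from 4 (and 6) and coming back at 10: the aryllithium from 4 (n-BuLi, THF, −78 °C) is added to the small aldehyde 4-(benzyloxy)-2-(tert-butyldimethylsilyloxy)benzaldehyde F2 (from commercial 4-(benzyloxy)-2-hydroxybenzaldehyde, TBSCl, imidazole) to give the diarylmethanol F3. Dess–Martin oxidation gives the diaryl ketone F4. The lithium acetylide of 5-ethynyl-1,2,3-tris(benzyloxy)benzene F5 (from 6 with the Ohira–Bestmann reagent, K2CO3, MeOH; then n-BuLi) adds to F4 as a slim nucleophile to give the propargylic alcohol F6. Hydroxyl-directed trans-hydroalumination with NaAlH2(OCH2CH2OCH3)2 in THF and protonolysis then gives the (E)-allylic alcohol 10.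

3. Step 9. Borane addition to the crowded trisubstituted alkene may be slow, or the facial selectivity may be poor. Fallback, setting out from 13 and coming back at 15: dihydroxylation with OsO4 (cat.) and N-methylmorpholine N-oxide in acetone/water, anti to ring B, should give the 3,4-cis-diol F7 (both hydroxyls β, ring D α). Ionic hydrogenation (Et3SiH, CF3CO2H, CH2Cl2, −78 to −40 °C) ionises only the tertiary, doubly benzylic 4-hydroxyl. Hydride is expected to enter axially on the β face, leaving ring D equatorial and trans to the 3-OH, which gives 15; the sense of this hydride delivery is the uncertain point of the fallback.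

Further compounds
F1 | step 8 | (2R)-7-(benzyloxy)-2-[3,4,5-tris(benzyloxy)phenyl]-4-[(2R,3S)-penta-O-benzylcatechin-8-yl]-2H-chromene (C2 epimer of 13) | C(c3ccccc3)Oc1ccc2c(c1)O[C@@H](c1cc(OCc3ccccc3)c(OCc3ccccc3)c(OCc3ccccc3)c1)C=C2c1c(OCc3ccccc3)cc(OCc3ccccc3)c2c1O[C@H](c4ccc(OCc3ccccc3)c(OCc3ccccc3)c4)[C@@H](OCc3ccccc3)C2
F2 | step 6 | 4-(benzyloxy)-2-(tert-butyldimethylsilyloxy)benzaldehyde | O=Cc1ccc(OCc2ccccc2)cc1O[Si](C)(C)C(C)(C)C
F3 | step 6 | [4-(benzyloxy)-2-(tert-butyldimethylsilyloxy)phenyl](penta-O-benzylcatechin-8-yl)methanol, both carbinol epimers | OC(c1ccc(OCc2ccccc2)cc1O[Si](C)(C)C(C)(C)C)c1c(OCc3ccccc3)cc(OCc3ccccc3)c2c1O[C@H](c4ccc(OCc3ccccc3)c(OCc3ccccc3)c4)[C@@H](OCc3ccccc3)C2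
F4 | step 6 | [4-(benzyloxy)-2-(tert-butyldimethylsilyloxy)phenyl](penta-O-benzylcatechin-8-yl)methanone | O=C(c1ccc(OCc2ccccc2)cc1O[Si](C)(C)C(C)(C)C)c1c(OCc3ccccc3)cc(OCc3ccccc3)c2c1O[C@H](c4ccc(OCc3ccccc3)c(OCc3ccccc3)c4)[C@@H](OCc3ccccc3)C2
F5 | step 6 | 5-ethynyl-1,2,3-tris(benzyloxy)benzene | C#Cc1cc(OCc2ccccc2)c(OCc2ccccc2)c(OCc2ccccc2)c1
F6 | step 6 | 1-[4-(benzyloxy)-2-(tert-butyldimethylsilyloxy)phenyl]-1-(penta-O-benzylcatechin-8-yl)-3-[3,4,5-tris(benzyloxy)phenyl]prop-2-yn-1-ol, both carbinol epimers | OC(C#Cc1cc(OCc2ccccc2)c(OCc2ccccc2)c(OCc2ccccc2)c1)(c1ccc(OCc2ccccc2)cc1O[Si](C)(C)C(C)(C)C)c1c(OCc3ccccc3)cc(OCc3ccccc3)c2c1O[C@H](c4ccc(OCc3ccccc3)c(OCc3ccccc3)c4)[C@@H](OCc3ccccc3)C2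
F7 | step 9 | 7-(benzyloxy)-2-[3,4,5-tris(benzyloxy)phenyl]-4-(penta-O-benzylcatechin-8-yl)chroman-3,4-diol, 2,3-trans-3,4-cis-diol with ring D trans to the 3-OH | C(c3ccccc3)Oc1ccc2c(c1)O[C@H](c1cc(OCc3ccccc3)c(OCc3ccccc3)c(OCc3ccccc3)c1)[C@@H](O)[C@]2(O)c1c(OCc3ccccc3)cc(OCc3ccccc3)c2c1O[C@H](c4ccc(OCc3ccccc3)c(OCc3ccccc3)c4)[C@@H](OCc3ccccc3)C2
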